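Readings and results are calculated for substances that don't exist; scatter was added.

As the chemist following the west flask, I wanted its order in free catalyst, and I took a plain catalytic step as the zero of my scale.

| setting | west | east | flask |
|---|---|---|---|
| left-handed substrate | 0.88 M | 0.59 M | 0.88 M |
| right-handed substrate | 0.88 M | 0.59 M | 0.88 M |
| solid reagent | 2 equiv | 2 equiv | 2.00 equiv |
| free catalyst | 2.7 mol% | 2.7 mol% | 2.7 mol% |
| impurity | 2.6 mM | 2.6 mM | 2.6 mM |
| remark | the very flask that is asked about, followed so far | run made earlier |  |

| run | time / min | left-handed product / % | left-handed substrate / % |
|---|---|---|---|
| west | 0.200 | 1.6 | 49.5 |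
| west | 0.667 | 3.3 | 46.6 |
| west | 1.00 | 5.1 | 44.3 |
| west | 1.50 | 7.9 | 42.2 |
| west | 2.50 | 14.0 | 35.7 |
| east | 1.50 | 6.0 | 42.7 |
| east | 3.00 | 14.1 | 35.2 |
| east | 6.00 | 25.8 | 24.0 |
| east | 10.0 | 36.0 | 13.9 |
| east | 20.0 | 46.6 | 1.8 |

(standard deviation of a reading: 0.5 percentage points)

- apparent order in free catalyst when 10% of the left-handed substrate and right-handed substrate together are converted (percent change of the rate of making left-handed product for one percent more free catalyst charged)

- free catalyst is single-handed; left-handed substrate and right-handed substrate are mirror images of each other, charged as a racemate, each of them at the stated concentration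
- given per volume of solution although it is solid: solid reagent
- steps that have been proposed: partner + free catalyst + left-handed substrate -> free catalyst + left-handed product; partner + free catalyst + right-handed substrate -> free catalyst + right-handed product; solid reagent <-> partner; free catalyst + impurity -> spent catalyst
- at the start none of the solid reagent is in solution

If the impurity takes one free catalyst each, west keeps 21.2 mM active out of 23.8 mM charged, so the plain order would be 1.12.

I doubted this. Let k be the first-order constant of left-handed substrate from the charge to a reading, with about the same part of that substrate consumed in each run. West gave 0.135 min⁻¹ and east 0.117 min⁻¹. East keeps 13.3 mM active by the same count, so the factor of 1.15 between the constants is less than the factor of 1.59 in active catalyst. East's constant also reached 0.204 min⁻¹ late, higher than early, as substrate fell.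

So I let the partner sit where dissolving matches use. Then τ, the inverse of k, is A/C + B·S, with C the active catalyst and S the substrate concentration. Solving the two runs gave a catalytic term A/C in west of 3.90 min. The catalyst share φ, meaning A/C over τ, was 0.525, so the rate-limiting step was shared, with about half of τ in the catalytic term. My order was φ times the plain order, 0.589.

Two objections remained. West's window runs past 10% conversion, but it straddles that point, so I left it uncorrected. One reading's scatter moves k by 4.16%, so I trusted my order to its first decimal.

The forecast gave 0.55, from 0.35 to 0.8, a little below mine, holding that “its supply from the solid partly limits the rate”.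

The west flask gave 0.56 at 10% conversion, reached at 1.69 min, under these steps:

    partner + free catalyst + left-handed substrate → free catalyst + left-handed product (k = 202 M⁻² min⁻¹)
    partner + free catalyst + right-handed substrate → free catalyst + right-handed product (k = 16.5 M⁻² min⁻¹)
    solid reagent ⇌ partner, rate k3*(cs3 - [partner]) while solid is left; crystals form when [partner] > cs3 (solubility = 0.0640 M, k = 3.43 min⁻¹)
    free catalyst + impurity → spent catalyst (k = 20400 M⁻¹ min⁻¹)

At 5.62 min west made partner 1.03 times as fast as it used it, each step taken net. Dividing by the plain order puts west's share at 0.500, beside my φ of 0.525. Carried to the east run's first 3.00 min, with A/C larger by the factor in active catalyst and τ as read there, φ becomes 0.723 and my order for east 0.865.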